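Everything rests on cutting the interflavan bond between C4 (ring C) of the third epicatechin unit and C8 (ring A) of the terminal unit. In one operation, BF3·OEt2 ionises a benzyl-protected trimer bearing a 4β-(2-ethoxyethoxy) group on its lowest unit and a bromine cap on C8 of its top unit; the C4 benzylic cation, stabilised by the 5,7-dioxygenated ring A, is captured by C8 of tetra-O-benzylepicatechin (a 3+1 Friedel–Crafts union). The cis 2-aryl and 3-hydroxyl groups of ring C block the α face, so the 4β (3,4-trans) bond forms. The trimer is grown by orthogonal hard (alkoxy) and soft (thioether) C4 activation from one oxidised monomer; a single hydrogenolysis finishes the synthesis.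

Key step: step 7

Remark: the target is taken as the natural tetramer of four (2R,3R)-epicatechin units joined by three 4β→8 bonds, with units counted 1 (top, free C8) to 4 (terminal, C4 methylene). The C4 cations through which steps 2 and 4 to 7 pass are transient ion pairs, described in the Why lines and not numbered.

Step 1
Reactants: 1 (−)-epicatechin
Product: 2 tetra-O-benzylepicatechin, (2R,3R)-5,7-bis(benzyloxy)-2-[3,4-bis(benzyloxy)phenyl]chroman-3-ol
Conditions: BnBr, K2CO3, DMF, 0 °C to rt, argon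
Reagents that add atoms: benzyl bromide BrCc1ccccc1
Why: Williamson ether synthesis, in which K2CO3 ionises only the four phenols (not the C3 alcohol), which are O-benzylated by SN2 attack on benzyl bromide, and no stereocentre is touched.

Step 2
Reactants: 2 tetra-O-benzylepicatechin
Product: 3 ethoxyethoxy monomer, (2R,3R,4S)-5,7-bis(benzyloxy)-2-[3,4-bis(benzyloxy)phenyl]-4-(2-ethoxyethoxy)chroman-3-ol (4β-alkoxy group, trans to the 3-hydroxyl group)
Conditions: DDQ, 2-ethoxyethanol, CH2Cl2, rt
Reagents that add atoms: 2-ethoxyethanol CCOCCO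
Why: DDQ benzylic C–H oxidation, in which hydride abstraction from C4 (activated by the 5- and 7-benzyloxy groups of ring A) gives a C4 cation that 2-ethoxyethanol captures on the β face, anti to the cis 2-aryl and 3-hydroxyl groups, which sets C4 as 4β (3,4-trans).

Step 3
Reactants: 3 ethoxyethoxy monomer
Product: 4 bromo-capped donor, (2R,3R,4S)-5,7-bis(benzyloxy)-2-[3,4-bis(benzyloxy)phenyl]-8-bromo-4-(2-ethoxyethoxy)chroman-3-ol
Conditions: NBS (1 equiv), CH2Cl2, −78 to −20 °C
Reagents that add atoms: N-bromosuccinimide O=C1CCC(=O)N1Br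
Why: Electrophilic aromatic bromination, in which C8 of ring A (flanked by O1 and one benzyloxy group) is the most accessible activated position while C6 lies between two benzyloxy groups, so one equivalent of NBS at low temperature should give the 8-bromide without touching the C4 ether or any stereocentre.

Step 4
Reactants: 3 ethoxyethoxy monomer
Product: 5 thioether monomer, (2R,3S,4S)-5,7-bis(benzyloxy)-2-[3,4-bis(benzyloxy)phenyl]-4-[(2,6-dimethylphenyl)sulfanyl]chroman-3-ol (4β-arylthio group, trans to the 3-hydroxyl group)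
Conditions: 2,6-dimethylbenzenethiol (excess), BF3·OEt2, CH2Cl2, −78 °C
Reagents that add atoms: 2,6-dimethylbenzenethiol Cc1cccc(C)c1S
Why: Lewis-acid SN1 thioetherification (thiolysis of the C4 ether), in which BF3·OEt2 ionises the C4–O bond and the thiol, a far better nucleophile than C8 of a second molecule, adds to the β face of the cation, so that C4 is again 4β.

Step 5
Reactants: 4 bromo-capped donor; 5 thioether monomer
Product: 6 dimer thioether, 8-bromo-octa-O-benzyl-epicatechin-(4β→8)-epicatechin carrying a 4β-(2,6-dimethylphenyl)sulfanyl group on C4 of the lower unit, both 3-hydroxyl groups free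
Conditions: BF3·OEt2, 4 Å MS, CH2Cl2, −78 to −40 °C
Reagents that add atoms: none
Why: Friedel–Crafts alkylation under hard Lewis-acid activation, in which BF3·OEt2 ionises only the C4–O ether of 4 (the C4–S bond of 5 is inert at this temperature, its 2,6-dimethylphenyl group shields sulfur from alkylation, and the bromine blocks self-coupling of 4), and C8 of 5 adds to the β face of the cation, which sets C4 of the upper unit as 4β.

Step 6
Reactants: 6 dimer thioether; 3 ethoxyethoxy monomer
Product: 7 trimer donor, 8-bromo-dodeca-O-benzyl-epicatechin-(4β→8)-epicatechin-(4β→8)-epicatechin carrying a 4β-(2-ethoxyethoxy) group on C4 of the lowest unit, three 3-hydroxyl groups free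
Conditions: I2, Ag2O, 4 Å MS, CH2Cl2, −78 to 0 °C
Reagents that add atoms: none
Why: Iodonium (thiophilic) activation of a benzylic thioether, the chemistry of thioglycoside donors, followed by Friedel–Crafts alkylation, in which I2/Ag2O ionises the C4–S bond of 6 under acid-free conditions that leave the C4 ether of 3 intact, and C8 of 3 adds to the β face, which sets C4 of unit 2 as 4β.

Step 7
Reactants: 7 trimer donor; 2 tetra-O-benzylepicatechin
Product: 8 protected tetramer, 8-bromo-hexadeca-O-benzyl-epicatechin-(4β→8)-epicatechin-(4β→8)-epicatechin-(4β→8)-epicatechin (bromine on C8 of unit 1, all sixteen phenols as benzyl ethers, four free 3-hydroxyl groups, three 4β→8 bonds)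
Conditions: BF3·OEt2, 2 (slight excess), 4 Å MS, CH2Cl2, −78 to −30 °C
Reagents that add atoms: none
Why: BF3·OEt2 binds the C4 alkoxy oxygen on unit 3 of 7 and ionises it to a C4 benzylic cation delocalised into the 5,7-dibenzyloxy ring A (a quinone-methide-like oxocarbenium ion); C8 of ring A of 2 attacks this cation and loss of the C8 proton restores the arene. The closest known reaction type is the Lewis-acid-mediated SN1 Friedel–Crafts alkylation of flavan-3-ol nucleophiles by 4-alkoxy- or 4-acyloxyflavans, the standard union of benzylated procyanidin units. No ring is closed. The one new stereocentre, C4 of unit 3, is under substrate control: the cis 2-aryl and 3-hydroxyl groups on the α face of the half-chair ring C leave only the β face open, so the 4β (3,4-trans) bond should result. The step needs attack by C8 and not C6 of 2, which the two benzyloxy groups flanking C6 secure, and cross-coupling in place of self-coupling, which is secured because every C8 of 7 is blocked (bromine on unit 1, flavanyl groups on units 2 and 3), so 2 is the only competent nucleophile and a near-equimolar union is possible. Low temperature protects the two interflavan bonds already present from acid-induced scission.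

Step 8
Reactants: 8 protected tetramer
Product: 9 the target tetramer, epicatechin-(4β→8)-epicatechin-(4β→8)-epicatechin-(4β→8)-epicatechin
Conditions: H2 (1 atm), Pd(OH)2/C, NaOAc, THF/MeOH/H2O, rt; filtration, Sephadex LH-20
Reagents that add atoms: none
Why: Heterogeneous palladium-catalysed hydrogenolysis should cleave the sixteen benzyl ethers and the C8–Br bond in one operation, NaOAc buffers the HBr so that the acid-labile interflavan bonds survive, and no stereocentre is affected.

Compound list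
1 | (−)-epicatechin, (2R,3R)-2-(3,4-dihydroxyphenyl)chroman-3,5,7-triol | Oc1cc(O)c2c(c1)O[C@H](c1ccc(O)c(O)c1)[C@H](O)C2 | starting material
2 | tetra-O-benzylepicatechin, (2R,3R)-5,7-bis(benzyloxy)-2-[3,4-bis(benzyloxy)phenyl]chroman-3-ol | c3ccccc3COc1cc(OCc3ccccc3)c2c(c1)O[C@H](c1ccc(OCc3ccccc3)c(OCc3ccccc3)c1)[C@H](O)C2 | intermediate
3 | ethoxyethoxy monomer, (2R,3R,4S)-4β-(2-ethoxyethoxy)-5,7,3',4'-tetra-O-benzylepicatechin | c3ccccc3COc1cc(OCc3ccccc3)c2c(c1)O[C@H](c1ccc(OCc3ccccc3)c(OCc3ccccc3)c1)[C@H](O)[C@H]2OCCOCC | intermediate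
4 | bromo-capped donor, (2R,3R,4S)-8-bromo-4β-(2-ethoxyethoxy)-5,7,3',4'-tetra-O-benzylepicatechin | c3ccccc3COc1cc(OCc3ccccc3)c2c(c1Br)O[C@H](c1ccc(OCc3ccccc3)c(OCc3ccccc3)c1)[C@H](O)[C@H]2OCCOCC | intermediate
5 | thioether monomer, (2R,3S,4S)-4β-[(2,6-dimethylphenyl)sulfanyl]-5,7,3',4'-tetra-O-benzylepicatechin | c3ccccc3COc1cc(OCc3ccccc3)c2c(c1)O[C@H](c1ccc(OCc3ccccc3)c(OCc3ccccc3)c1)[C@H](O)[C@H]2Sc1c(C)cccc1C | intermediate
6 | dimer thioether, 8-bromo-octa-O-benzyl-epicatechin-(4β→8)-epicatechin with a 4β-(2,6-dimethylphenyl)sulfanyl group on the lower unit | c3ccccc3COc1cc(OCc3ccccc3)c2c(c1Br)O[C@H](c1ccc(OCc3ccccc3)c(OCc3ccccc3)c1)[C@H](O)[C@H]2c1c(OCc3ccccc3)cc(OCc3ccccc3)c2c1O[C@H](c1ccc(OCc3ccccc3)c(OCc3ccccc3)c1)[C@H](O)[C@H]2Sc1c(C)cccc1C | intermediate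
7 | trimer donor, 8-bromo-dodeca-O-benzyl-epicatechin-(4β→8)-epicatechin-(4β→8)-epicatechin with a 4β-(2-ethoxyethoxy) group on the lowest unit | c3ccccc3COc1cc(OCc3ccccc3)c2c(c1Br)O[C@H](c1ccc(OCc3ccccc3)c(OCc3ccccc3)c1)[C@H](O)[C@H]2c1c(OCc3ccccc3)cc(OCc3ccccc3)c2c1O[C@H](c1ccc(OCc3ccccc3)c(OCc3ccccc3)c1)[C@H](O)[C@H]2c1c(OCc3ccccc3)cc(OCc3ccccc3)c2c1O[C@H](c1ccc(OCc3ccccc3)c(OCc3ccccc3)c1)[C@H](O)[C@H]2OCCOCC | intermediate
8 | protected tetramer, 8-bromo-hexadeca-O-benzyl-epicatechin-(4β→8)-epicatechin-(4β→8)-epicatechin-(4β→8)-epicatechin | c3ccccc3COc1cc(OCc3ccccc3)c2c(c1Br)O[C@H](c1ccc(OCc3ccccc3)c(OCc3ccccc3)c1)[C@H](O)[C@H]2c1c(OCc3ccccc3)cc(OCc3ccccc3)c2c1O[C@H](c1ccc(OCc3ccccc3)c(OCc3ccccc3)c1)[C@H](O)[C@H]2c1c(OCc3ccccc3)cc(OCc3ccccc3)c2c1O[C@H](c1ccc(OCc3ccccc3)c(OCc3ccccc3)c1)[C@H](O)[C@H]2c1c(OCc3ccccc3)cc(OCc3ccccc3)c2c1O[C@H](c1ccc(OCc3ccccc3)c(OCc3ccccc3)c1)[C@H](O)C2 | intermediate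
9 | the target tetramer, epicatechin-(4β→8)-epicatechin-(4β→8)-epicatechin-(4β→8)-epicatechin | Oc1cc(O)c2c(c1)O[C@H](c1ccc(O)c(O)c1)[C@H](O)[C@H]2c1c(O)cc(O)c2c1O[C@H](c1ccc(O)c(O)c1)[C@H](O)[C@H]2c1c(O)cc(O)c2c1O[C@H](c1ccc(O)c(O)c1)[C@H](O)[C@H]2c1c(O)cc(O)c2c1O[C@H](c1ccc(O)c(O)c1)[C@H](O)C2 | target

Total step count: 8. Longest linear sequence: 7 steps (steps 1, 2, 3, 5, 6, 7, 8; step 4 is the side branch to 5).

Steps most likely to fail

Step 6. The iodonium reagent may iodinate the free C8 position of 3 instead of activating sulfur, or traces of acid may ionise the C4 ether of 3 or of 7 and start uncontrolled chain growth. The fallback sets out from 4 and 2 and comes back at 7; the leaving group is no longer carried through a coupling but installed afterwards by C–H oxidation. 4 is coupled with 2 (BF3·OEt2, CH2Cl2, −78 °C) to give the bromo-capped octa-O-benzyl dimer F1. DDQ and 2-ethoxyethanol then oxidise its only benzylic methylene, C4 of the lower unit, to the dimeric 4β-(2-ethoxyethoxy) donor F2. F2 is coupled with 2 under BF3·OEt2 to give the bromo-capped dodeca-O-benzyl trimer F3, and a second DDQ/2-ethoxyethanol oxidation at C4 of the lowest unit should give 7.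

Step 7. The Lewis acid may cleave or scramble the interflavan bonds of the trimer, capture of the hindered cation may be slow enough for elimination toward a flav-3-ene to compete, or part of the attack may go through C6. The fallback sets out from 3, 2 and 6 and comes back at 8; it is a 2+2 union under acid-free soft activation, so that no oligomer meets a strong Lewis acid. 3 is coupled with an excess of 2 (BF3·OEt2, CH2Cl2, −78 °C) to give the bromine-free octa-O-benzyl dimer F4, whose only free C8 is on its upper unit. 6 and F4 are then joined with I2/Ag2O (4 Å MS, CH2Cl2, −78 to 0 °C) to give 8.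

Step 8. The sixteen-fold debenzylation may stall as the partly deprotected intermediates become polar and bromide slows the catalyst, and interflavan bonds may undergo acidolysis if the HBr is not fully buffered. The fallback sets out from 8 and comes back at 9. Bromine is removed first by a radical chain reduction (n-Bu3SnH, AIBN, toluene, 90 °C) to give the hexadeca-O-benzyl tetramer F5, which is then hydrogenolysed under halide-free neutral conditions (H2, Pd(OH)2/C, THF/MeOH/H2O, rt) to give 9.

Further compounds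
F1 | step 6 | bromo-capped octa-O-benzyl dimer, 8-bromo-octa-O-benzyl-epicatechin-(4β→8)-epicatechin | c3ccccc3COc1cc(OCc3ccccc3)c2c(c1Br)O[C@H](c1ccc(OCc3ccccc3)c(OCc3ccccc3)c1)[C@H](O)[C@H]2c1c(OCc3ccccc3)cc(OCc3ccccc3)c2c1O[C@H](c1ccc(OCc3ccccc3)c(OCc3ccccc3)c1)[C@H](O)C2
F2 | step 6 | dimeric 4β-(2-ethoxyethoxy) donor, F1 with a 4β-(2-ethoxyethoxy) group on C4 of the lower unit | c3ccccc3COc1cc(OCc3ccccc3)c2c(c1Br)O[C@H](c1ccc(OCc3ccccc3)c(OCc3ccccc3)c1)[C@H](O)[C@H]2c1c(OCc3ccccc3)cc(OCc3ccccc3)c2c1O[C@H](c1ccc(OCc3ccccc3)c(OCc3ccccc3)c1)[C@H](O)[C@H]2OCCOCC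
F3 | step 6 | bromo-capped dodeca-O-benzyl trimer, 8-bromo-dodeca-O-benzyl-epicatechin-(4β→8)-epicatechin-(4β→8)-epicatechin | c3ccccc3COc1cc(OCc3ccccc3)c2c(c1Br)O[C@H](c1ccc(OCc3ccccc3)c(OCc3ccccc3)c1)[C@H](O)[C@H]2c1c(OCc3ccccc3)cc(OCc3ccccc3)c2c1O[C@H](c1ccc(OCc3ccccc3)c(OCc3ccccc3)c1)[C@H](O)[C@H]2c1c(OCc3ccccc3)cc(OCc3ccccc3)c2c1O[C@H](c1ccc(OCc3ccccc3)c(OCc3ccccc3)c1)[C@H](O)C2
F4 | step 7 | bromine-free octa-O-benzyl dimer, octa-O-benzyl-epicatechin-(4β→8)-epicatechin | c3ccccc3COc1cc(OCc3ccccc3)c2c(c1)O[C@H](c1ccc(OCc3ccccc3)c(OCc3ccccc3)c1)[C@H](O)[C@H]2c1c(OCc3ccccc3)cc(OCc3ccccc3)c2c1O[C@H](c1ccc(OCc3ccccc3)c(OCc3ccccc3)c1)[C@H](O)C2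
F5 | step 8 | hexadeca-O-benzyl tetramer, hexadeca-O-benzyl-epicatechin-(4β→8)-epicatechin-(4β→8)-epicatechin-(4β→8)-epicatechin | c3ccccc3COc1cc(OCc3ccccc3)c2c(c1)O[C@H](c1ccc(OCc3ccccc3)c(OCc3ccccc3)c1)[C@H](O)[C@H]2c1c(OCc3ccccc3)cc(OCc3ccccc3)c2c1O[C@H](c1ccc(OCc3ccccc3)c(OCc3ccccc3)c1)[C@H](O)[C@H]2c1c(OCc3ccccc3)cc(OCc3ccccc3)c2c1O[C@H](c1ccc(OCc3ccccc3)c(OCc3ccccc3)c1)[C@H](O)[C@H]2c1c(OCc3ccccc3)cc(OCc3ccccc3)c2c1O[C@H](c1ccc(OCc3ccccc3)c(OCc3ccccc3)c1)[C@H](O)C2
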